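**Plan**
- Retrosynthesis: the silyl ether and the two MOM ethers are removed last, then ring A is cut at C6–C7. The C7 phenol carbon lies between oxygenated C6 and C8–H, which marks it as a former ketene carbon that closed onto an enol ether carbon (C6) across the C4a=C8a bond of pyranone ring C.
- The ketene is traced to a diazoacetyl group on C8a (C7 from a carboxyl carbon, C8 from a diazomethane equivalent), and the enol ether to a CH2CHO chain on C4a.
- Ring C is cut at O1–C8a, then at C4a–C8a (oxalate) and C3–C4 (butanoate); the remaining ring B ketone ArCOCH2OMOM is cut at C2–C3.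
- Forward: ring B aldehyde → α-alkoxy ketone → two Claisen-type acylations join the chain → ring C by cyclodehydration → side-chain adjustment → ring A by Wolff rearrangement and electrocyclization → deprotection.
- Stereochemistry: the target has no stereocentre and no stereogenic double bond; the enol ether geometry and the transient sp3 C6 are erased on aromatization.

Key step: step 12

Assumption: the silyl enol ether is drawn and carried as the E isomer; any Z isomer formed in step 9 is expected to converge on the same phenol, because the sp3 carbon made in the ring closure is lost on tautomerization.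
Ar = 4-(methoxymethoxy)-3-[(3-methylbut-2-en-1-yl)oxy]phenyl; ring A positions use flavone numbering.

**Step 1**
Reactants: 1 3,4-dihydroxybenzaldehyde
Product: 2 3-hydroxy-4-(methoxymethoxy)benzaldehyde
Conditions: MOMCl (1.05 equiv), K2CO3 (1.1 equiv), acetone, 0 °C → rt
Reagents that add atoms: chloromethyl methyl ether, COCCl
Why: The 4-OH para to the formyl group is the more acidic phenol, so with one equivalent of base its phenoxide is the one alkylated (regioselective Williamson-type O-alkylation).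

**Step 2**
Reactants: 2 3-hydroxy-4-(methoxymethoxy)benzaldehyde; 3 1-bromo-3-methylbut-2-ene (prenyl bromide)
Product: 4 4-(methoxymethoxy)-3-[(3-methylbut-2-en-1-yl)oxy]benzaldehyde
Conditions: K2CO3, DMF, rt
Reagents that add atoms: none
Why: Williamson ether synthesis of the remaining phenol by SN2 attack at the primary carbon of the allylic bromide.

**Step 3**
Reactants: 4 4-(methoxymethoxy)-3-[(3-methylbut-2-en-1-yl)oxy]benzaldehyde; 5 tributyl[(methoxymethoxy)methyl]stannane
Product: 7 2-(methoxymethoxy)-1-Ar-ethan-1-ol (racemic), via (methoxymethoxy)methyllithium 6 (not isolated)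
Conditions: 5, n-BuLi, THF, –78 °C; then 4, –78 °C; H2O
Reagents that add atoms: none
Why: Tin–lithium exchange gives an α-alkoxymethyllithium (hydroxymethyl anion equivalent) that adds 1,2 to the aldehyde; the new carbinol centre is racemic and is removed in step 4.

**Step 4**
Reactants: 7 2-(methoxymethoxy)-1-Ar-ethan-1-ol
Product: 8 2-(methoxymethoxy)-1-Ar-ethan-1-one
Conditions: Dess–Martin periodinane, CH2Cl2, 0 °C → rt
Reagents that add atoms: none
Why: Dess–Martin oxidation of a benzylic secondary alcohol to the aryl ketone, which leaves the MOM ethers and the prenyl alkene alone.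

**Step 5**
Reactants: 8 2-(methoxymethoxy)-1-Ar-ethan-1-one; 9 methyl 4,4-dimethoxybutanoate
Product: 10 6,6-dimethoxy-2-(methoxymethoxy)-1-Ar-hexane-1,3-dione (racemic, enolizable)
Conditions: NaH (2.5 equiv), THF, 0 → 60 °C; then AcOH
Reagents that add atoms: none
Why: Crossed Claisen condensation at the only enolizable carbon of 8 (the CH2 between carbonyl and OMOM, the acylation type used in Allan–Robinson and Baker–Venkataraman flavonol syntheses), driven by formation of the stabilized diketonate.

**Step 6**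
Reactants: 10 6,6-dimethoxy-2-(methoxymethoxy)-1-Ar-hexane-1,3-dione; 11 diallyl oxalate
Product: 12 prop-2-en-1-yl 3-(2,2-dimethoxyethyl)-5-(methoxymethoxy)-2,4,6-trioxo-6-Ar-hexanoate (mixture of tautomers)
Conditions: LiN(iPr)2 (2.1 equiv), THF, –78 → 0 °C; LiN(SiMe3)2 (1.0 equiv), –78 °C; 11 (1.5 equiv), –78 → –40 °C; AcOH
Reagents that add atoms: none
Why: γ-Acylation of a β-diketone dianion: the second deprotonation can only occur at the C4 methylene, this terminal carbanion attacks the oxalate, and the silylamide takes up the acidic proton of the product so that the dianion is not quenched.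

**Step 7**
Reactants: 12 prop-2-en-1-yl 3-(2,2-dimethoxyethyl)-5-(methoxymethoxy)-2,4,6-trioxo-6-Ar-hexanoate
Product: 13 prop-2-en-1-yl 3-(2,2-dimethoxyethyl)-5-(methoxymethoxy)-4-oxo-6-Ar-4H-pyran-2-carboxylate
Conditions: PPh3, CCl4, Et3N, THF, rt
Reagents that add atoms: none
Why: Appel-type cyclodehydration of a 1,3,5-tricarbonyl compound to the 4-pyranone (one enol oxygen is activated as an oxyphosphonium and displaced by the other terminal enol oxygen in a six-ring closure) under buffered conditions that spare the acetal and MOM groups and avoid the furan that protic acid would make from the γ-keto acetal.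

**Step 8**
Reactants: 13 prop-2-en-1-yl 3-(2,2-dimethoxyethyl)-5-(methoxymethoxy)-4-oxo-6-Ar-4H-pyran-2-carboxylate
Product: 14 prop-2-en-1-yl 5-(methoxymethoxy)-4-oxo-3-(2-oxoethyl)-6-Ar-4H-pyran-2-carboxylate
Conditions: aq. HCl (0.5 M)/THF, 0 °C → rt; used crude
Reagents that add atoms: water, O
Why: Dilute-acid hydrolysis of a dimethyl acetal, which should be far faster than cleavage of the aryl MOM or prenyl ethers, and at the pyranone stage no ketone is left for furan formation.

**Step 9**
Reactants: 14 prop-2-en-1-yl 5-(methoxymethoxy)-4-oxo-3-(2-oxoethyl)-6-Ar-4H-pyran-2-carboxylate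
Product: 15 prop-2-en-1-yl 3-[(E)-2-(tert-butyldimethylsilyloxy)ethenyl]-5-(methoxymethoxy)-4-oxo-6-Ar-4H-pyran-2-carboxylate
Conditions: tBuMe2SiOTf (1.2 equiv), Et3N (2 equiv), CH2Cl2, –78 → 0 °C
Reagents that add atoms: tert-butyldimethylsilyl trifluoromethanesulfonate, CC(C)(C)[Si](C)(C)OS(=O)(=O)C(F)(F)F
Why: Silyl triflate/amine enol silylation of an aldehyde whose α-CH2 is acidified by the pyranone; the E isomer, with the silyloxy group turned away from the flanking ring substituents, should be favoured, and fast O-silylation at low temperature should outrun lactonization onto the neighbouring ester.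

**Step 10**
Reactants: 15 prop-2-en-1-yl 3-[(E)-2-(tert-butyldimethylsilyloxy)ethenyl]-5-(methoxymethoxy)-4-oxo-6-Ar-4H-pyran-2-carboxylate
Product: 16 potassium 3-[(E)-2-(tert-butyldimethylsilyloxy)ethenyl]-5-(methoxymethoxy)-4-oxo-6-Ar-4H-pyran-2-carboxylate
Conditions: Pd(PPh3)4 (3 mol %), potassium 2-ethylhexanoate (1.0 equiv), EtOAc/CH2Cl2, rt; salt collected after dilution with Et2O
Reagents that add atoms: potassium 2-ethylhexanoate, CCCCC(CC)C(=O)[O-].[K+]
Why: Tsuji–Trost deallylation, in which zerovalent palladium ionizes the allyl carboxylate much faster than the hindered aryl prenyl ether and 2-ethylhexanoate takes over the allyl group, so the carboxylate salt forms without acid or hydroxide and the silyl enol ether and pyranone are untouched.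

**Step 11**
Reactants: 16 potassium 3-[(E)-2-(tert-butyldimethylsilyloxy)ethenyl]-5-(methoxymethoxy)-4-oxo-6-Ar-4H-pyran-2-carboxylate; 17 (trimethylsilyl)diazomethane
Product: 19 2-(diazoacetyl)-3-[(E)-2-(tert-butyldimethylsilyloxy)ethenyl]-5-(methoxymethoxy)-6-Ar-4H-pyran-4-one, via acid chloride 18 (not isolated)
Conditions: (COCl)2 (1.05 equiv), CH2Cl2, –20 → 0 °C; then 17 (2 equiv), MeCN, 0 °C; concentrate
Reagents that add atoms: none
Why: A carboxylate salt and oxalyl chloride give the acid chloride without HCl or a free acid next to the silyl enol ether, and acylation of the silyl diazomethane (Arndt–Eistert-type diazoketone synthesis) follows, with chloride taking the silyl group from carbon.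

**Step 12**
Reactants: 19 2-(diazoacetyl)-3-[(E)-2-(tert-butyldimethylsilyloxy)ethenyl]-5-(methoxymethoxy)-6-Ar-4H-pyran-4-one
Product: 22 6-(tert-butyldimethylsilyloxy)-7-hydroxy-3-(methoxymethoxy)-2-Ar-4H-chromen-4-one, via dienylketene 20 (not isolated), via cyclohexadienone 21 (not isolated)
Conditions: hν (blue LEDs, ca. 440 nm), degassed toluene (0.005 M), rt → 40 °C
Reagents that add atoms: none
Why: Excitation of the diazoketone expels N2 with 1,2-shift of the pyranone carbon (Wolff rearrangement), so the former diazo carbon becomes C8 on C8a and the former carbonyl carbon becomes the ketene carbon C7 of 20. The ketene C7=C8, the ring bond C8a=C4a and the enol ether C5=C6 form a hexatriene whose central double bond is held cis by ring C, and thermal disrotatory six-electron electrocyclization forms C6–C7 and closes ring A as the 2,4-cyclohexadienone 21, which enolizes to the C7 phenol 22. The closest known reaction type is the dienylketene electrocyclization that ends Wolff-based benzannulations to phenols; no stereocentre remains because the sp3 C6 of 21 is lost on tautomerization, which also makes the enol ether geometry irrelevant. The selectivity needed is rearrangement over capture of the carbene by the neighbouring enol ether, and metal-free direct photolysis in a non-nucleophilic solvent, where the s-Z diazoketone rearranges as N2 leaves, should secure it, while the electron-rich C6 terminus is polarity-matched to the electrophilic ketene carbon. Visible light addresses the weak diazo band and should largely spare the aryl prenyl ether and the 3-alkoxy pyranone chromophore, and high dilution keeps the new phenol from acylating unreacted ketene.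

**Step 13**
Reactants: 22 6-(tert-butyldimethylsilyloxy)-7-hydroxy-3-(methoxymethoxy)-2-Ar-4H-chromen-4-one
Product: 23 6,7-dihydroxy-3-(methoxymethoxy)-2-Ar-4H-chromen-4-one
Conditions: Bu4NF (1.1 equiv), AcOH (1.2 equiv), THF, 0 °C
Reagents that add atoms: none
Why: Fluoride cleavage of an aryl silyl ether, buffered with acetic acid so that the catechol is not exposed as an oxidizable phenoxide.

**Step 14**
Reactants: 23 6,7-dihydroxy-3-(methoxymethoxy)-2-Ar-4H-chromen-4-one
Product: 24 3,6,7-trihydroxy-2-{4-hydroxy-3-[(3-methylbut-2-en-1-yl)oxy]phenyl}-4H-chromen-4-one (CNP0086069.0)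
Conditions: Me3SiOTf (6 equiv), 2,2'-bipyridyl (9 equiv), MeCN, 0 °C → rt; then H2O
Reagents that add atoms: none
Why: Silyl triflate/2,2'-bipyridyl cleavage of aromatic MOM ethers, in which the acetal carbon is passed to the pyridine nitrogen and the phenols are released as trimethylsilyl ethers that hydrolyse on work-up, so no protic acid strong enough to ionize the prenyl ether is present.

**Compound list** (Ar as defined above)
1 | 3,4-dihydroxybenzaldehyde | O=Cc1ccc(O)c(O)c1 | starting material
2 | 3-hydroxy-4-(methoxymethoxy)benzaldehyde | O=Cc1ccc(OCOC)c(O)c1 | intermediate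
3 | 1-bromo-3-methylbut-2-ene (prenyl bromide) | CC(C)=CCBr | starting material
4 | 4-(methoxymethoxy)-3-[(3-methylbut-2-en-1-yl)oxy]benzaldehyde | O=Cc1ccc(OCOC)c(OCC=C(C)C)c1 | intermediate
5 | tributyl[(methoxymethoxy)methyl]stannane | CCCC[Sn](CCCC)(CCCC)COCOC | starting material
6 | (methoxymethoxy)methyllithium | [Li]COCOC | intermediate
7 | 2-(methoxymethoxy)-1-Ar-ethan-1-ol (racemic) | OC(COCOC)c1ccc(OCOC)c(OCC=C(C)C)c1 | intermediate
8 | 2-(methoxymethoxy)-1-Ar-ethan-1-one | O=C(COCOC)c1ccc(OCOC)c(OCC=C(C)C)c1 | intermediate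
9 | methyl 4,4-dimethoxybutanoate | COC(=O)CCC(OC)OC | starting material
10 | 6,6-dimethoxy-2-(methoxymethoxy)-1-Ar-hexane-1,3-dione (racemic, enolizable) | COCOC(C(=O)CCC(OC)OC)C(=O)c1ccc(OCOC)c(OCC=C(C)C)c1 | intermediate
11 | diallyl oxalate | C=CCOC(=O)C(=O)OCC=C | starting material
12 | prop-2-en-1-yl 3-(2,2-dimethoxyethyl)-5-(methoxymethoxy)-2,4,6-trioxo-6-Ar-hexanoate (stereocentres labile) | C=CCOC(=O)C(=O)C(CC(OC)OC)C(=O)C(OCOC)C(=O)c1ccc(OCOC)c(OCC=C(C)C)c1 | intermediate
13 | prop-2-en-1-yl 3-(2,2-dimethoxyethyl)-5-(methoxymethoxy)-4-oxo-6-Ar-4H-pyran-2-carboxylate | C=CCOC(=O)c1oc(-c2ccc(OCOC)c(OCC=C(C)C)c2)c(OCOC)c(=O)c1CC(OC)OC | intermediate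
14 | prop-2-en-1-yl 5-(methoxymethoxy)-4-oxo-3-(2-oxoethyl)-6-Ar-4H-pyran-2-carboxylate | C=CCOC(=O)c1oc(-c2ccc(OCOC)c(OCC=C(C)C)c2)c(OCOC)c(=O)c1CC=O | intermediate
15 | prop-2-en-1-yl 3-[(E)-2-(tert-butyldimethylsilyloxy)ethenyl]-5-(methoxymethoxy)-4-oxo-6-Ar-4H-pyran-2-carboxylate | C=CCOC(=O)c1oc(-c2ccc(OCOC)c(OCC=C(C)C)c2)c(OCOC)c(=O)c1/C=C/O[Si](C)(C)C(C)(C)C | intermediate
16 | potassium 3-[(E)-2-(tert-butyldimethylsilyloxy)ethenyl]-5-(methoxymethoxy)-4-oxo-6-Ar-4H-pyran-2-carboxylate | [K+].[O-]C(=O)c1oc(-c2ccc(OCOC)c(OCC=C(C)C)c2)c(OCOC)c(=O)c1/C=C/O[Si](C)(C)C(C)(C)C | intermediate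
17 | (trimethylsilyl)diazomethane | C[Si](C)(C)C=[N+]=[N-] | starting material
18 | 3-[(E)-2-(tert-butyldimethylsilyloxy)ethenyl]-5-(methoxymethoxy)-4-oxo-6-Ar-4H-pyran-2-carbonyl chloride | ClC(=O)c1oc(-c2ccc(OCOC)c(OCC=C(C)C)c2)c(OCOC)c(=O)c1/C=C/O[Si](C)(C)C(C)(C)C | intermediate
19 | 2-(diazoacetyl)-3-[(E)-2-(tert-butyldimethylsilyloxy)ethenyl]-5-(methoxymethoxy)-6-Ar-4H-pyran-4-one | [N-]=[N+]=CC(=O)c1oc(-c2ccc(OCOC)c(OCC=C(C)C)c2)c(OCOC)c(=O)c1/C=C/O[Si](C)(C)C(C)(C)C | intermediate
20 | 2-{3-[(E)-2-(tert-butyldimethylsilyloxy)ethenyl]-5-(methoxymethoxy)-4-oxo-6-Ar-4H-pyran-2-yl}ethen-1-one (dienylketene) | O=C=Cc1oc(-c2ccc(OCOC)c(OCC=C(C)C)c2)c(OCOC)c(=O)c1/C=C/O[Si](C)(C)C(C)(C)C | intermediate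
21 | 6-(tert-butyldimethylsilyloxy)-3-(methoxymethoxy)-2-Ar-6H-chromene-4,7-dione (racemic at C6) | O=C1C=C2OC(c3ccc(OCOC)c(OCC=C(C)C)c3)=C(OCOC)C(=O)C2=CC1O[Si](C)(C)C(C)(C)C | intermediate
22 | 6-(tert-butyldimethylsilyloxy)-7-hydroxy-3-(methoxymethoxy)-2-Ar-4H-chromen-4-one | CC(C)=CCOc1cc(-c2oc3cc(O)c(O[Si](C)(C)C(C)(C)C)cc3c(=O)c2OCOC)ccc1OCOC | intermediate
23 | 6,7-dihydroxy-3-(methoxymethoxy)-2-Ar-4H-chromen-4-one | CC(C)=CCOc1cc(-c2oc3cc(O)c(O)cc3c(=O)c2OCOC)ccc1OCOC | intermediate
24 | 3,6,7-trihydroxy-2-{4-hydroxy-3-[(3-methylbut-2-en-1-yl)oxy]phenyl}-4H-chromen-4-one | CC(C)=CCOc1cc(-c2oc3cc(O)c(O)cc3c(=O)c2O)ccc1O | target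

Total step count: 14. Longest linear sequence: 14 steps (from 1).

**Steps most likely to fail**

Step 12. The carbene or excited diazoketone may be captured by the neighbouring electron-rich silyl enol double bond (cyclopropanation), or the O–Si bond may be lost, before the 1,2-shift occurs. The fallback changes the enol partner to a less nucleophilic, hydrolytically robust enol ester. It sets out from 14: Ac2O, Et3N and catalytic DMAP in CH2Cl2 should give the enol acetate allyl ester F1. Deallylation as in step 10 gives the potassium carboxylate F2, and oxalyl chloride gives the acid chloride F3, which with 17 gives the diazoketone F4. Irradiation as in step 12 should lead through the ketene F5 and the cyclohexadienone F6 to the 6-acetoxy-7-hydroxychromone F7. K2CO3 in MeOH at 0 °C under argon removes the acetate, and the route is rejoined at 23.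

Step 6. The acidic triketo ester may transfer a proton to unreacted dianion, and the amide bases may attack the oxalate, so that acylation stalls. The fallback replaces the dianion by a neutral nucleophile. It sets out from 10: LiN(iPr)2 (2.1 equiv) in THF followed by Me3SiCl at –78 °C gives the 1,3-bis(trimethylsilyloxy)diene F8 (mixture of double-bond isomers, geometry immaterial). Mukaiyama-type γ-acylation of F8 with allyl chlorooxoacetate (ClC(=O)C(=O)OCC=C) in CH2Cl2 at –78 °C and aqueous work-up returns to the route at 12.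

Step 11. Oxalyl chloride or the acid chloride may C-acylate the silyl enol ether, or chloride may remove its silyl group, during carboxylate activation. The fallback reverses the order so that the enol ether is made last. It sets out from 13: deallylation as in step 10 gives the potassium carboxylate F9. Oxalyl chloride gives the acid chloride F10, which with 17 gives the acetal diazoketone F11. Pyridinium p-toluenesulfonate in wet acetone at 40 °C unmasks the aldehyde diazoketone F12. tBuMe2SiOTf (1.1 equiv) and Et3N in CH2Cl2 at –78 °C, where O-silylation of the aldehyde should outrun C-silylation of the diazo carbon, return to the route at 19.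

**Further compounds**
F1 | step 12 | prop-2-en-1-yl 3-[(E)-2-acetoxyethenyl]-5-(methoxymethoxy)-4-oxo-6-Ar-4H-pyran-2-carboxylate | C=CCOC(=O)c1oc(-c2ccc(OCOC)c(OCC=C(C)C)c2)c(OCOC)c(=O)c1/C=C/OC(C)=O
F2 | step 12 | potassium 3-[(E)-2-acetoxyethenyl]-5-(methoxymethoxy)-4-oxo-6-Ar-4H-pyran-2-carboxylate | [K+].[O-]C(=O)c1oc(-c2ccc(OCOC)c(OCC=C(C)C)c2)c(OCOC)c(=O)c1/C=C/OC(C)=O
F3 | step 12 | 3-[(E)-2-acetoxyethenyl]-5-(methoxymethoxy)-4-oxo-6-Ar-4H-pyran-2-carbonyl chloride | ClC(=O)c1oc(-c2ccc(OCOC)c(OCC=C(C)C)c2)c(OCOC)c(=O)c1/C=C/OC(C)=O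
F4 | step 12 | (E)-2-[2-(diazoacetyl)-5-(methoxymethoxy)-4-oxo-6-Ar-4H-pyran-3-yl]ethenyl acetate | [N-]=[N+]=CC(=O)c1oc(-c2ccc(OCOC)c(OCC=C(C)C)c2)c(OCOC)c(=O)c1/C=C/OC(C)=O
F5 | step 12 | (E)-2-[5-(methoxymethoxy)-4-oxo-2-(2-oxoethenyl)-6-Ar-4H-pyran-3-yl]ethenyl acetate (ketene) | O=C=Cc1oc(-c2ccc(OCOC)c(OCC=C(C)C)c2)c(OCOC)c(=O)c1/C=C/OC(C)=O
F6 | step 12 | 3-(methoxymethoxy)-4,7-dioxo-2-Ar-6,7-dihydro-4H-chromen-6-yl acetate (racemic at C6) | O=C1C=C2OC(c3ccc(OCOC)c(OCC=C(C)C)c3)=C(OCOC)C(=O)C2=CC1OC(C)=O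
F7 | step 12 | 7-hydroxy-3-(methoxymethoxy)-4-oxo-2-Ar-4H-chromen-6-yl acetate | CC(C)=CCOc1cc(-c2oc3cc(O)c(OC(C)=O)cc3c(=O)c2OCOC)ccc1OCOC
F8 | step 6 | 6,6-dimethoxy-2-(methoxymethoxy)-1,3-bis(trimethylsilyloxy)-1-Ar-hexa-1,3-diene (mixture of double-bond isomers) | COCOC(=C(O[Si](C)(C)C)c1ccc(OCOC)c(OCC=C(C)C)c1)C(O[Si](C)(C)C)=CCC(OC)OC
F9 | step 11 | potassium 3-(2,2-dimethoxyethyl)-5-(methoxymethoxy)-4-oxo-6-Ar-4H-pyran-2-carboxylate | [K+].[O-]C(=O)c1oc(-c2ccc(OCOC)c(OCC=C(C)C)c2)c(OCOC)c(=O)c1CC(OC)OC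
F10 | step 11 | 3-(2,2-dimethoxyethyl)-5-(methoxymethoxy)-4-oxo-6-Ar-4H-pyran-2-carbonyl chloride | ClC(=O)c1oc(-c2ccc(OCOC)c(OCC=C(C)C)c2)c(OCOC)c(=O)c1CC(OC)OC
F11 | step 11 | 2-(diazoacetyl)-3-(2,2-dimethoxyethyl)-5-(methoxymethoxy)-6-Ar-4H-pyran-4-one | [N-]=[N+]=CC(=O)c1oc(-c2ccc(OCOC)c(OCC=C(C)C)c2)c(OCOC)c(=O)c1CC(OC)OC
F12 | step 11 | 2-[2-(diazoacetyl)-5-(methoxymethoxy)-4-oxo-6-Ar-4H-pyran-3-yl]acetaldehyde | [N-]=[N+]=CC(=O)c1oc(-c2ccc(OCOC)c(OCC=C(C)C)c2)c(OCOC)c(=O)c1CC=O
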